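The numbers in the tables were computed for substances that don't exist, and the scatter is random.

The dusk run leaves 21.6 % of substrate and 26.2 % of open intermediate at 40.0 h, and that leftover has 20.0 h still to run.

| setting | summer | noon | dusk | Friday's | Monday's | Thursday's |
|---|---|---|---|---|---|---|
| substrate | 1.1 M | 1.1 M | 1.1 M | 1.1 M | 1.1 M | 1.1 M |
| capture agent | 0.049 M | 0.068 M | 0.074 M | 0.0550 M | 0.0660 M | 0.0790 M |
| remark | run made earlier | run made earlier | run made earlier |  |  |  |
| time |  |  |  | 2.5 d | 2.5 d | 2.5 d |

| run | time / h | substrate / % | open intermediate / % | isomer of the product / % | target / % |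
|---|---|---|---|---|---|
| summer | 4.00 | 85.0 | 11.7 | 1.3 | 0.6 |
| summer | 10.0 | 67.1 | 21.5 | 1.1 | 5.3 |
| summer | 20.0 | 46.5 | 29.2 | 5.3 | 13.7 |
| summer | 30.0 | 30.4 | 28.4 | 6.6 | 24.2 |
| summer | 40.0 | 22.2 | 26.2 | 9.8 | 32.2 |
| noon | 4.00 | 84.3 | 10.5 | 0 | 0.7 |
| noon | 10.0 | 66.2 | 22.0 | 2.0 | 4.6 |
| noon | 20.0 | 45.3 | 29.3 | 4.4 | 13.5 |
| noon | 30.0 | 31.8 | 28.9 | 6.6 | 22.9 |
| noon | 40.0 | 21.7 | 24.8 | 9.9 | 31.7 |
| dusk | 4.00 | 83.9 | 11.1 | 0 | 0.7 |
| dusk | 10.0 | 66.7 | 22.4 | 0.6 | 4.3 |
| dusk | 20.0 | 45.6 | 28.9 | 3.9 | 13.3 |
| dusk | 30.0 | 31.5 | 29.4 | 6.9 | 23.0 |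
| dusk | 40.0 | 21.6 | 26.2 | 9.8 | 32.3 |

(standard deviation of a reading: 0.5 percentage points)

1. which of these there is most of at the end, counted by the substrate in it, Friday's (isomer of the product / substrate / target / open intermediate)
2. which of these there is most of at the end, counted by the substrate in it, Monday's (isomer of the product / substrate / target / open intermediate)
3. which of these there is most of at the end, counted by the substrate in it, Thursday's (isomer of the product / substrate / target / open intermediate)
4. the largest of these amounts at the end, in percent of the substrate charged, Friday's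
5. the largest of these amounts at the end, in percent of the substrate charged, Monday's
6. the largest of these amounts at the end, in percent of the substrate charged, Thursday's



Target at 40.0 h reads 32.2 %, 31.7 % and 32.3 % across the capture agent charges, so I reckon on dusk and carry it to Friday's, Monday's and Thursday's. I carry one number, the hand-over constant κ, the target gained per hour per unit of [open intermediate], read between 20.0 h and 40.0 h:

κ = 0.0334 /h

The isomer's constant read the same way is 0.0104 /h, a selectivity factor of 3.21. Substrate falls with 0.0374 /h.

Now the curve, in points per 10.0 h. Target starts flat: at 4.00 h, κ[open intermediate] gives 3.7 percentage points. Its slope steepens to 9.8 points with the 29.4 % read at 30.0 h, and I place the knee, where my feed from substrate meets my drain to target and isomer, near 27.5 h. Dusk's target lies below both substrate and open intermediate at 30.0 h and above both at 40.0 h.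

At 40.0 h I reckon feed at 8.1 points and drain at 11 points, so open intermediate moves by:

net at 40.0 h = −3.4 points

How does that drift? By 60 h I reckon substrate at 10.2 %, and the net becomes −4.7 points. Averaging the two:

[open intermediate] at the end = 18.1 %
target at the end = 47.1 %

Isomer comes to 14.4 %, so I expect target on top.

The forecast names target for each flask, with 46 % (37 % to 51 %), 47 % (40 % to 51 %) and 47 % (43 % to 51 %): “Target stays my expectation in all three”.

Friday's ends with target on top at 45.7 %, Monday's with target at 45.5 %, Thursday's with target at 45.3 %.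

    substrate → open intermediate (k = 9.60 × 10⁻⁶ /s)
    open intermediate + capture agent → trapped intermediate (k = 7.60 × 10⁻⁶ /M/s)
    open intermediate ⇌ isomer of the product (K = 3.10, k = 3.10 × 10⁻⁶ /s)
    open intermediate ⇌ target (K = 12.0, k = 9.80 × 10⁻⁶ /s)
    2 substrate → homo dimer (k = 9.10 × 10⁻⁷ /M/s)

With Thursday's simulated 18.5 % of open intermediate, κ still gives 6.2 points per 10.0 h at the end. Thursday's read at 25 h instead is the same reckoning from dusk's 13.3 % at 20.0 h: with the 29.3 % of open intermediate standing there, κ gives 18.2 %. That flask holds 18.5 % of target, with substrate still on top at 37.6 %.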